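**Plan** (labdane numbering; β is the face of CH3-20)
- Late cuts: the 13,14-epoxide (Sharpless epoxidation of the 13E allylic alcohol), the C4–CH3 bond (reductive methylation of a C3=C4 enoate) and C7–H (hydrogenolysis of an allylic C7–O–C19 lactone).
- Key cut: ring A at C1–C2 and C5–C10, which opens ring B as well. Ring A with the C19 carboxyl on C4 is, as its C3=C4 enoate, the retron of an intramolecular Diels–Alder reaction of the diene C2=C3–C4=C5 with the isopropenyl alkene C10=C1. C7 of ring B is allylic to the C8=C17 methylene, so C19 can be tied to an oxygen on C7 as a temporary six-membered lactone.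
- Forward: (S)-limonene oxide supplies C9 with C10/C20/C1, C7–C8 and C11–C13/C16. The aldehyde arm is grown into C17, the C7 carbinol and the C4–C6/C19 ynoate, the side chain is completed, the vinyl lactone is made, and one thermal step closes rings A and B together.
- Stereochemistry: C9 from the chiral pool; C7 (temporary) by catalyst control; C5 and C10 by the lactone-enforced cis-selective cycloaddition; C4 by enolate methylation anti to CH3-20; C13 and C14 by reagent-controlled epoxidation.

Key step: step 10

Remark: the target is read as drawn, an A/B-cis (5-epi) labdane in which H-5, CH3-20, the C9 side chain and the ester carbon C19 all lie on the β face.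

**Route**

Step 1
Reactants: 1 (4S)-limonene 1,2-oxide (commercial cis/trans mixture)
Product: 3 (3S)-6-oxo-3-(prop-1-en-2-yl)heptanal, via (4S)-limonene-1,2-diol 2 (not isolated)
Conditions: H5IO6 (1.2 equiv), THF/H2O 4:1, 0 °C → rt
Reagents that add atoms: water, O
Why: Acid-promoted epoxide hydration followed by Malaprade glycol cleavage converts both epoxide diastereomers into the same keto aldehyde and leaves the isopropenyl group and the C9 stereocentre (chiral pool, S) untouched.

Step 2
Reactants: 3 (3S)-6-oxo-3-(prop-1-en-2-yl)heptanal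
Product: 4 (3R)-2-methylidene-6-oxo-3-(prop-1-en-2-yl)heptanal
Conditions: 37% aqueous CH2O (1.2 equiv), pyrrolidine (10 mol %), propionic acid (10 mol %), i-PrOH, 45 °C
Reagents that add atoms: formaldehyde, C=O
Why: Amine-catalysed α-methylenation (Mannich condensation and elimination through the pyrrolidine enamine) is selective for the aldehyde over the methyl ketone and adds C17, while C9 cannot epimerise because its hydrogen is not conjugated with the carbonyl group (only its CIP descriptor changes).

Step 3
Reactants: 4 (3R)-2-methylidene-6-oxo-3-(prop-1-en-2-yl)heptanal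
Product: 5 (5R,7R)-7-hydroxy-6-methylidene-5-(prop-1-en-2-yl)dec-9-yn-2-one
Conditions: allenylboronic acid pinacol ester (1.5 equiv), (R)-3,3'-bis(2,4,6-triisopropylphenyl)-1,1'-binaphthyl-2,2'-diyl hydrogen phosphate ((R)-TRIP, 10 mol %), 4 Å molecular sieves, cyclohexane, 0 °C → rt; aqueous work-up
Reagents that add atoms: allenylboronic acid pinacol ester, C=C=CB1OC(C)(C)C(C)(C)O1
Why: Chiral phosphoric acid-catalysed allenylboration (SE2′ propargylation through a closed six-membered transition state) reacts with the aldehyde only, and the catalyst antipode that directs attack to the Re face of the aldehyde (taken to be the R catalyst) sets the carbinol carbon (labdane C7) as R by reagent control over the remote C9 centre.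

Step 4
Reactants: 5 (5R,7R)-7-hydroxy-6-methylidene-5-(prop-1-en-2-yl)dec-9-yn-2-one
Product: 6 ethyl (2E,6R,8R)-8-hydroxy-3-methyl-7-methylidene-6-(prop-1-en-2-yl)undec-2-en-10-ynoate
Conditions: (EtO)2P(O)CH2CO2Et (2.0 equiv), NaH (1.9 equiv), THF, 0 → 40 °C; the minor 2Z isomer is removed by chromatography
Reagents that add atoms: triethyl phosphonoacetate, CCOC(=O)CP(=O)(OCC)OCC
Why: Horner–Wadsworth–Emmons olefination of the methyl ketone by a stabilised phosphonate anion, which is too weakly basic to deprotonate the alcohol or the alkyne, should favour the 2E enoate with the longer chain trans to the ester.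

Step 5
Reactants: 6 ethyl (2E,6R,8R)-8-hydroxy-3-methyl-7-methylidene-6-(prop-1-en-2-yl)undec-2-en-10-ynoate
Product: 7 (2E,6R,8R)-3-methyl-7-methylidene-6-(prop-1-en-2-yl)undec-2-en-10-yne-1,8-diol
Conditions: i-Bu2AlH (3.5 equiv), CH2Cl2, −78 °C; aqueous potassium sodium tartrate
Reagents that add atoms: none
Why: 1,2-Reduction of the conjugated ester by the aluminium hydride at low temperature gives the allylic alcohol without touching the alkyne or the isolated alkenes.

Step 6
Reactants: 7 (2E,6R,8R)-3-methyl-7-methylidene-6-(prop-1-en-2-yl)undec-2-en-10-yne-1,8-diol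
Product: 8 (4R,6R,9E)-9-methyl-5-methylidene-6-(prop-1-en-2-yl)-11-(triisopropylsilyloxy)undec-9-en-1-yn-4-ol
Conditions: i-Pr3SiCl (1.05 equiv), imidazole (2.2 equiv), CH2Cl2, 0 °C
Reagents that add atoms: chlorotriisopropylsilane, CC(C)[Si](Cl)(C(C)C)C(C)C
Why: Silylation with the bulky chlorosilane is selective for the primary allylic hydroxyl over the hindered secondary C7 carbinol.

Step 7
Reactants: 8 (4R,6R,9E)-9-methyl-5-methylidene-6-(prop-1-en-2-yl)-11-(triisopropylsilyloxy)undec-9-en-1-yn-4-ol
Product: 9 methyl (5R,7R,10E)-5-hydroxy-10-methyl-6-methylidene-7-(prop-1-en-2-yl)-12-(triisopropylsilyloxy)dodec-10-en-2-ynoate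
Conditions: n-BuLi (2.1 equiv), THF, −78 °C; then ClCO2Me (1.05 equiv), −78 → −40 °C; aqueous NH4Cl
Reagents that add atoms: methyl chloroformate, COC(=O)Cl
Why: Double deprotonation gives the alkoxide acetylide dianion, whose more nucleophilic carbon end is acylated by one equivalent of the chloroformate at low temperature (acetylide C-acylation) to give the ynoate.

Step 8
Reactants: 9 methyl (5R,7R,10E)-5-hydroxy-10-methyl-6-methylidene-7-(prop-1-en-2-yl)-12-(triisopropylsilyloxy)dodec-10-en-2-ynoate
Product: 11 (6R)-6-[(3R,6E)-6-methyl-3-(prop-1-en-2-yl)-8-(triisopropylsilyloxy)octa-1,6-dien-2-yl]-3-(tributylstannyl)-5,6-dihydro-2H-pyran-2-one, via open-chain stannyl hydroxy ester 10 (not isolated)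
Conditions: Bu3SnH (1.1 equiv), Pd(PPh3)4 (2 mol %), THF, 0 °C; filtration through alumina; then pyridinium p-toluenesulfonate (cat.), toluene, 50 °C
Reagents that add atoms: tributyltin hydride, CCCC[SnH](CCCC)CCCC
Why: Palladium-catalysed syn hydrostannation of the ynoate places tin on the α carbon and hydrogen on the β carbon, so that the ester stands cis to the C6 chain and the δ-hydroxy ester closes under mild acid to the six-membered unsaturated lactone (lactonisation).

Step 9
Reactants: 11 (6R)-6-[(3R,6E)-6-methyl-3-(prop-1-en-2-yl)-8-(triisopropylsilyloxy)octa-1,6-dien-2-yl]-3-(tributylstannyl)-5,6-dihydro-2H-pyran-2-one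
Product: 12 (6R)-3-ethenyl-6-[(3R,6E)-6-methyl-3-(prop-1-en-2-yl)-8-(triisopropylsilyloxy)octa-1,6-dien-2-yl]-5,6-dihydro-2H-pyran-2-one
Conditions: vinyl iodide (3 equiv), copper thiophene-2-carboxylate Cu(O2CC4H3S) (1.5 equiv), N-methylpyrrolidone, 0 °C → rt, dark; used at once
Reagents that add atoms: vinyl iodide, C=CI
Why: Copper-mediated Stille-type coupling (Liebeskind) joins the α-stannyl enoate to vinyl iodide with retention at C4 and avoids zerovalent palladium, which could ionise the allylic lactone.

Step 10
Reactants: 12 (6R)-3-ethenyl-6-[(3R,6E)-6-methyl-3-(prop-1-en-2-yl)-8-(triisopropylsilyloxy)octa-1,6-dien-2-yl]-5,6-dihydro-2H-pyran-2-one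
Product: 13 (5S,7R,9R,10R)-15-(triisopropylsilyloxy)labda-3,8(17),13E-trien-19,7-olide
Conditions: o-dichlorobenzene (0.005 M), 2,6-di-tert-butyl-4-methylphenol (5 mol %), degassed, sealed vessel, 180 °C
Reagents that add atoms: none
Why: Heating triggers a concerted, suprafacial [4+2] cycloaddition in which the semicyclic diene C2=C3–C4=C5 of the 3-vinyl-dihydropyranone (LUMO lowered by the C19 carbonyl) combines with the unactivated, electron-rich isopropenyl alkene C10=C1 to form C1–C2 and C5–C10 together. The closest known reaction type is the thermal type 1 intramolecular Diels–Alder reaction of 1,7,9-decatrienes with 1,1-disubstituted dienophiles, which delivers decalins with an angular methyl group. Ring A closes through the boat-like six-centre array of the cycloaddition, and ring B closes at the same time as the tether ring C5–C6–C7–C8–C9–C10 in a chair that the lactone bridges 1,3-diaxially, so that a bridged bicyclic δ-lactone results. C5 is controlled by C7, because C19 and O7 are held cis by the lactone and the C8 arm can reach only the face of C5 on which it stands, which leaves H5 trans to O7; C10 is controlled by the same ring, because with C9 forced under the diene (endo) only the rotamer with C1 below C2 is productive and the methyl group is exo, hence cis to H5. The step needs cis ring fusion and a single diene face: the trans-fused mode requires a C4=C5–C6–C7 torsion near 150°, which the lactone ring (locked near 30°) cannot reach, so only the endo-tether mode is possible. The 7R carbinol is matched with the limonene-derived C9, which then carries its side chain equatorial (exo, cis to CH3-20) and H9 towards the lactone carbonyl, so that no competing diastereomeric pathway is available.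

Step 11
Reactants: 13 (5S,7R,9R,10R)-15-(triisopropylsilyloxy)labda-3,8(17),13E-trien-19,7-olide
Product: 14 (5S,9S,10R)-15-(triisopropylsilyloxy)labda-3,8(17),13E-trien-19-oic acid
Conditions: Pd2(dba)3·CHCl3 (2.5 mol %), n-Bu3P (10 mol %), HCO2H (3 equiv), Et3N (4 equiv), 1,4-dioxane, 80 °C; aqueous citric acid
Reagents that add atoms: none
Why: Tsuji–Trost ionisation of the allylic C7–O bond (axial and parallel to the C8=C17 π orbital) followed by decarboxylative hydride transfer from the palladium formate to the more substituted allyl terminus C7 (Tsuji formate reduction) should give the exocyclic alkene and free the C19 acid.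

Step 12
Reactants: 14 (5S,9S,10R)-15-(triisopropylsilyloxy)labda-3,8(17),13E-trien-19-oic acid
Product: 15 methyl (5S,9S,10R)-15-(triisopropylsilyloxy)labda-3,8(17),13E-trien-19-oate
Conditions: MeI (3 equiv), K2CO3 (2 equiv), DMF, rt
Reagents that add atoms: iodomethane, CI
Why: SN2 O-methylation of the potassium carboxylate gives the methyl ester needed for clean enolate chemistry.

Step 13
Reactants: 15 methyl (5S,9S,10R)-15-(triisopropylsilyloxy)labda-3,8(17),13E-trien-19-oate
Product: 16 methyl (4S,5S,9S,10R)-15-(triisopropylsilyloxy)labda-8(17),13E-dien-19-oate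
Conditions: Li (2.5 equiv), t-BuOH (1.0 equiv), liquid NH3/THF, −78 °C; then MeI (10 equiv), −78 → 0 °C
Reagents that add atoms: iodomethane, CI
Why: Dissolving-metal reductive alkylation reduces the conjugated ester to its C4 enolate, which iodomethane should attack from the α face, anti to the axial C10 methyl group in the ring A chair that keeps H5 equatorial to avoid A(1,3) strain with the exocyclic enolate, so that the ester ends β as in podocarpate-type C4 alkylations.

Step 14
Reactants: 16 methyl (4S,5S,9S,10R)-15-(triisopropylsilyloxy)labda-8(17),13E-dien-19-oate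
Product: 17 methyl (4S,5S,9S,10R,13E)-15-hydroxylabda-8(17),13-dien-19-oate
Conditions: n-Bu4NF (1.5 equiv), THF, 0 °C → rt
Reagents that add atoms: none
Why: Fluoride-induced desilylation frees the primary allylic alcohol.

Step 15
Reactants: 17 methyl (4S,5S,9S,10R,13E)-15-hydroxylabda-8(17),13-dien-19-oate
Product: 18 methyl (4S,5S,9S,10R,13R,14R)-13,14-epoxy-15-hydroxylabd-8(17)-en-19-oate (target CNP0175926.1)
Conditions: Ti(Oi-Pr)4 (10 mol %), D-(−)-diethyl tartrate (12 mol %), t-BuOOH (2 equiv, in decane), 4 Å molecular sieves, CH2Cl2, −20 °C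
Reagents that add atoms: tert-butyl hydroperoxide, CC(C)(C)OO
Why: Katsuki–Sharpless asymmetric epoxidation acts only on the allylic alcohol alkene, and the D-(−)-tartrate complex delivers oxygen to the face of the 13E alkene that gives the 13R,14R epoxy alcohol by reagent control.

**Compound list**

1 | (4S)-limonene 1,2-oxide, (4S)-1-methyl-4-(prop-1-en-2-yl)-7-oxabicyclo[4.1.0]heptane, cis/trans mixture at the epoxide | CC12OC1C[C@H](CC2)C(=C)C | starting material
2 | (4S)-1-methyl-4-(prop-1-en-2-yl)cyclohexane-1,2-diol (from both epoxides; not isolated) | CC1(O)C(O)C[C@H](CC1)C(=C)C | intermediate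
3 | (3S)-6-oxo-3-(prop-1-en-2-yl)heptanal | O=CC[C@H](CCC(C)=O)C(C)=C | intermediate
4 | (3R)-2-methylidene-6-oxo-3-(prop-1-en-2-yl)heptanal | O=CC(=C)[C@H](CCC(C)=O)C(C)=C | intermediate
5 | (5R,7R)-7-hydroxy-6-methylidene-5-(prop-1-en-2-yl)dec-9-yn-2-one | C#CC[C@@H](O)C(=C)[C@H](CCC(C)=O)C(C)=C | intermediate
6 | ethyl (2E,6R,8R)-8-hydroxy-3-methyl-7-methylidene-6-(prop-1-en-2-yl)undec-2-en-10-ynoate | C#CC[C@@H](O)C(=C)[C@H](CC/C(C)=C/C(=O)OCC)C(C)=C | intermediate
7 | (2E,6R,8R)-3-methyl-7-methylidene-6-(prop-1-en-2-yl)undec-2-en-10-yne-1,8-diol | C#CC[C@@H](O)C(=C)[C@H](CC/C(C)=C/CO)C(C)=C | intermediate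
8 | (4R,6R,9E)-9-methyl-5-methylidene-6-(prop-1-en-2-yl)-11-(triisopropylsilyloxy)undec-9-en-1-yn-4-ol | C#CC[C@@H](O)C(=C)[C@H](CC/C(C)=C/CO[Si](C(C)C)(C(C)C)C(C)C)C(C)=C | intermediate
9 | methyl (5R,7R,10E)-5-hydroxy-10-methyl-6-methylidene-7-(prop-1-en-2-yl)-12-(triisopropylsilyloxy)dodec-10-en-2-ynoate | COC(=O)C#CC[C@@H](O)C(=C)[C@H](CC/C(C)=C/CO[Si](C(C)C)(C(C)C)C(C)C)C(C)=C | intermediate
10 | methyl (2E,5R,7R,10E)-5-hydroxy-10-methyl-6-methylidene-7-(prop-1-en-2-yl)-2-(tributylstannyl)-12-(triisopropylsilyloxy)dodeca-2,10-dienoate (ester cis to C6; not isolated) | COC(=O)/C(=C\C[C@@H](O)C(=C)[C@H](CC/C(C)=C/CO[Si](C(C)C)(C(C)C)C(C)C)C(C)=C)[Sn](CCCC)(CCCC)CCCC | intermediate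
11 | (6R)-6-[(3R,6E)-6-methyl-3-(prop-1-en-2-yl)-8-(triisopropylsilyloxy)octa-1,6-dien-2-yl]-3-(tributylstannyl)-5,6-dihydro-2H-pyran-2-one | O=C1C([Sn](CCCC)(CCCC)CCCC)=CC[C@@H](O1)C(=C)[C@H](CC/C(C)=C/CO[Si](C(C)C)(C(C)C)C(C)C)C(C)=C | intermediate
12 | (6R)-3-ethenyl-6-[(3R,6E)-6-methyl-3-(prop-1-en-2-yl)-8-(triisopropylsilyloxy)octa-1,6-dien-2-yl]-5,6-dihydro-2H-pyran-2-one | O=C1C(C=C)=CC[C@@H](O1)C(=C)[C@H](CC/C(C)=C/CO[Si](C(C)C)(C(C)C)C(C)C)C(C)=C | intermediate
13 | (5S,7R,9R,10R)-15-(triisopropylsilyloxy)labda-3,8(17),13E-trien-19,7-olide (A/B cis; O7 trans to H5 and to CH3-20; side chain cis to CH3-20) | C=C1[C@H]2C[C@@H]3C(=CCC[C@]3(C)[C@H]1CC/C(C)=C/CO[Si](C(C)C)(C(C)C)C(C)C)C(=O)O2 | intermediate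
14 | (5S,9S,10R)-15-(triisopropylsilyloxy)labda-3,8(17),13E-trien-19-oic acid | C=C1CC[C@@H]2C(C(=O)O)=CCC[C@]2(C)[C@H]1CC/C(C)=C/CO[Si](C(C)C)(C(C)C)C(C)C | intermediate
15 | methyl (5S,9S,10R)-15-(triisopropylsilyloxy)labda-3,8(17),13E-trien-19-oate | C=C1CC[C@@H]2C(C(=O)OC)=CCC[C@]2(C)[C@H]1CC/C(C)=C/CO[Si](C(C)C)(C(C)C)C(C)C | intermediate
16 | methyl (4S,5S,9S,10R)-15-(triisopropylsilyloxy)labda-8(17),13E-dien-19-oate | C=C1CC[C@H]2[C@](C)(CCC[C@]2(C)C(=O)OC)[C@H]1CC/C(C)=C/CO[Si](C(C)C)(C(C)C)C(C)C | intermediate
17 | methyl (4S,5S,9S,10R,13E)-15-hydroxylabda-8(17),13-dien-19-oate | C=C1CC[C@H]2[C@](C)(CCC[C@]2(C)C(=O)OC)[C@H]1CC/C(C)=C/CO | intermediate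
18 | methyl (4S,5S,9S,10R,13R,14R)-13,14-epoxy-15-hydroxylabd-8(17)-en-19-oate | C=C1CC[C@H]2[C@](C)(CCC[C@]2(C)C(=O)OC)[C@H]1CC[C@@]1(C)O[C@@H]1CO | target

**Totals**

Total step count: 15. Longest linear sequence: 15 steps (from 1).

**Steps most likely to fail**

1. Step 10 (intramolecular Diels–Alder). Bond formation at the fully substituted C10 may be slower than thermal oligomerisation of the vinyl lactone or ene-type side reactions. Fallback: the thermal pericyclic step is replaced by a metal-templated [4+2]. Compound 12 is treated with a cationic monovalent rhodium catalyst, [Rh(cod)(C10H8)]SbF6 (5 mol %), in 1,2-dichloroethane at 40–60 °C, so that oxidative cyclisation of diene and alkene on rhodium and reductive elimination give 13. The lactone still allows only the cis-fused product. The fallback sets out from 12, returns at 13 and makes no new compound.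

2. Step 13 (reductive methylation). Over-reduction (loss of the allylic silyl ether or reduction of the ester) or protonation of the enolate before alkylation may occur under dissolving-metal conditions. Fallback: reduction and alkylation are separated. Compound 15 is reduced at C3=C4 with Mg in MeOH, which leaves isolated alkenes and the silyl ether alone, to the saturated ester methyl 15-(triisopropylsilyloxy)-18-norlabda-8(17),13E-dien-19-oate F1 (C4 epimers, both usable). This is deprotonated with LiN(i-Pr)2 in THF at −78 °C and methylated with MeI in the presence of N,N'-dimethylpropyleneurea under the same facial control. The fallback sets out from 15 and returns at 16.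

3. Step 11 (hydrogenolysis of the lactone). Ionisation of the bridged lactone may be slow because palladium must approach anti to the leaving group past the axial C10 methyl group, or hydride may be delivered to the exocyclic terminus C17 so that the alkene moves into ring B. Fallback: the lactone is opened first and the hydride source is bound to the substrate. Compound 13 with NaOMe in MeOH at 0 °C should give the hydroxy ester methyl (5S,7R,9R,10R)-7-hydroxy-15-(triisopropylsilyloxy)labda-3,8(17),13E-trien-19-oate F2. Formic acetic anhydride and pyridine convert it into the allylic formate methyl (5S,7R,9R,10R)-7-(formyloxy)-15-(triisopropylsilyloxy)labda-3,8(17),13E-trien-19-oate F3. Pd(OAc)2 (5 mol %) and n-Bu3P (20 mol %) in 1,4-dioxane at rt to 40 °C then give 15 by loss of CO2 and hydride transfer within the palladium formate complex in the now flexible cis-decalin. The fallback sets out from 13 and returns at 15, so step 12 is no longer needed.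

**Further compounds**

F0 | step 10 | none | none
F1 | step 13 | methyl 15-(triisopropylsilyloxy)-18-norlabda-8(17),13E-dien-19-oate (C4 epimers; C5, C9 and C10 as in 15) | C=C1CC[C@@H]2C(C(=O)OC)CCC[C@]2(C)[C@H]1CC/C(C)=C/CO[Si](C(C)C)(C(C)C)C(C)C
F2 | step 11 | methyl (5S,7R,9R,10R)-7-hydroxy-15-(triisopropylsilyloxy)labda-3,8(17),13E-trien-19-oate | C=C1[C@H](O)C[C@@H]2C(C(=O)OC)=CCC[C@]2(C)[C@H]1CC/C(C)=C/CO[Si](C(C)C)(C(C)C)C(C)C
F3 | step 11 | methyl (5S,7R,9R,10R)-7-(formyloxy)-15-(triisopropylsilyloxy)labda-3,8(17),13E-trien-19-oate | C=C1[C@H](OC=O)C[C@@H]2C(C(=O)OC)=CCC[C@]2(C)[C@H]1CC/C(C)=C/CO[Si](C(C)C)(C(C)C)C(C)C
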